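2.58 is the ligand ratio of Friday's flask, the added ligand charged divided by the catalyst charged, and it is the number I ask you to watch when you take over this bench.

Each flask holds substrate, catalyst, added ligand and protic impurity, and partner is dosed in at a steady rate.

common to all: protic impurity 10.5 mM
- north-west: substrate 8.2 mM; partner 140 mM (fed, over 6.0 d); free catalyst 2.2 mM; added ligand 3.1 mM; run made earlier
- north: substrate 33 mM; partner 140 mM (fed, over 6.0 d); free catalyst 2.2 mM; added ligand 3.1 mM; run made earlier
- west: substrate 35 mM; partner 140 mM (fed, over 6.0 d); free catalyst 2 mM; added ligand 3.1 mM; run made earlier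
- Friday's: substrate 50 mM; partner 140 mM (fed, over 6.0 d); free catalyst 1.2 mM; added ligand 3.1 mM; time 12 d
- Wednesday's: substrate 12 mM; partner 140 mM (fed, over 1.5 d); free catalyst 2.2 mM; added ligand 1.0 mM; time 12 d
- Thursday's: substrate 35 mM; partner 140 mM (fed, over 6.0 d); free catalyst 2.2 mM; added ligand 3.1 mM; time 12 d
- Saturday's: substrate 35 mM; partner 140 mM (fed, over 3.0 d); free catalyst 4.0 mM; added ligand 3.1 mM; time 12 d

- north-west (time / d: target / %): 0.625: 2.3; 1.04: 5.8; 1.67: 14.2; 3.00: 27.5; 5.00: 42.6; 8.00: 58.6
- north (time / d: target / %): 0.625: 0.6; 1.04: 6.0; 1.67: 8.4; 3.00: 19.7; 5.00: 34.8; 8.00: 52.1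
- west (time / d: target / %): 0.625: 0.4; 1.25: 6.5; 2.50: 14.3; 4.00: 23.5; 8.00: 48.0

(scatter of a reading: 1 percentage point)

* the flasks put in order of amount of target, in percent of the substrate charged, best first, at 12 d (Friday's / Wednesday's / Thursday's / Saturday's)
* the same order at 2.5 d (Friday's / Wednesday's / Thursday's / Saturday's)
* the amount of target, in percent of the substrate charged of the flask you put first, at 12 d
* the amount of target, in percent of the substrate charged of the flask you put last, at 12 d

- no earlier run changes the charge of added ligand; that part of a forecast is a guess

The earlier runs stand above a ratio of one: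

north-west 1.41, north 1.41, west 1.55

The west run, with less catalyst against the same added ligand, gives 48.0% at 8.00 d, less than the north run's 52.1%, though its substrate differs a little too. My guess, which no run tests, is that each added ligand takes up one catalyst. A ratio below one then leaves catalyst over, and a ratio above one leaves ligand over. For the new flasks I reckon:

Wednesday's 0.455
Saturday's 0.775
Thursday's 1.41
Friday's 2.58

Wednesday's and Saturday's stand below one, and Wednesday's ratio is lower than Saturday's. When you come at 2.5 d, I expect the flasks in order of rising ratio, though substrate and feed differ among them too: Wednesday's, Saturday's, Thursday's, Friday's. Expect Thursday's near the west run's 14.3%. The ratio does not say how long the catalyst lasts, so I leave the order at 12 d open. Please leave the added ligand as charged, since the ratio is reckoned from that charge.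

The forecast gives Saturday's > Wednesday's > Thursday's > Friday's at 12 d, from 90% down to 42%, and Saturday's > Wednesday's > Thursday's > Friday's at 2.5 d, with Saturday's first where my ratio puts Wednesday's, and it calls the lower ligand “an untested guess”.

The flasks give Saturday's > Wednesday's > Thursday's > Friday's at 12 d, from 92.2% to 36.3%, and Wednesday's > Saturday's > Thursday's > Friday's at 2.5 d, with 57.8% in Wednesday's and 6.10% in Friday's.

    substrate + free catalyst → catalyst intermediate A (k = 0.550 M⁻¹ min⁻¹)
    partner + catalyst intermediate A → catalyst intermediate B (k = 0.120 M⁻¹ min⁻¹)
    catalyst intermediate B ⇌ released group + catalyst intermediate C (K = 0.0310 M, k = 0.0400 min⁻¹)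
    catalyst intermediate C → free catalyst + target (k = 0.460 min⁻¹)
    free catalyst + added ligand ⇌ idle complex, settled at all times (K = 9200 M⁻¹)
    2 free catalyst → spent catalyst (k = 0.690 M⁻¹ min⁻¹)
    partner + protic impurity → quenched reagent (k = 0.160 M⁻¹ min⁻¹)

Friday's, at ratio 2.58, ends at 36.3% at 12 d. Part of the reason is the binding of free catalyst and added ligand into idle complex, an off-cycle form, and part is the length of the run: without that binding Friday's reaches 83.4%, and left until 120 d it reaches 98.2%. At 12 d, 83.3% of Friday's catalyst stands as idle complex. The neighbour of Friday's charged with 0.78 mM of added ligand has ratio 0.650, and at 12.0 d it holds 35.9% of its catalyst as idle complex and has reached 73.5%.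

The readings are calculated on assumed constants, noise included.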